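**Retrosynthetic overview**
1. Rings are lettered A–E along the chain (A and E the dimethylated triketone rings, B, C and D the arenes). Cutting the two outer CH2 bridges gives the three-arene core B–C–D and two butanoylfilicinic acid units, each delivered as its aminomethyl derivative.
2. Rings B and D are unmade together. Each is the Claisen-cyclised form of a 4-hydroxy-6-(2-oxopentyl)-2-pyrone, so the core comes from a bis-pyrone by a twofold pyrone-to-acylphloroglucinol ring transformation (key step).
3. The bis-pyrone comes from bought butanoylphloroglucinol (ring C) and two molecules of the pyrone, joined through the pyrone's aminomethyl derivative. Ring C has exactly two free carbons and the pyrone one nucleophilic carbon, so bridging stops at the 2:1 stage.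
4. The pyrone comes from triacetic acid lactone dianion and methyl butanoate. Rings A and E come from butanoylphloroglucinol by dearomatising gem-dimethylation.
5. Ring order: C bought; B and D formed together in step 3; A and E attached last in step 5.

Assumption: the target has no stereocentre (each CMe2 carbon carries two identical methyl groups), so it is achiral and the drawn structure is its only stereoisomer; 1-(2,4,6-trihydroxyphenyl)butan-1-one is taken as a catalogue compound; where two molecules of one compound or reagent enter a product, it is entered twice on its line.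

**Route**

Step 1
Reactants: 1 4-hydroxy-6-methyl-2H-pyran-2-one (triacetic acid lactone); 2 methyl butanoate
Product: 3 4-hydroxy-6-(2-oxopentyl)-2H-pyran-2-one
Conditions: LiN(i-Pr)2 (4.2 equiv), 1 (2.1 equiv), THF, −78 to −20 °C; then 2 (1.0 equiv), −78 to 0 °C; 1 M HCl
Reagents that add atoms: none
Why: Claisen-type C-acylation of the O,C-dianion of 1, whose vinylogous 6-methyl carbanion is the only strongly nucleophilic site; the second equivalent of dianion deprotonates the more acidic product (excess 1 is recovered), and no stereocentre is formed.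

Step 2
Reactants: 3 4-hydroxy-6-(2-oxopentyl)-2H-pyran-2-one; 3 4-hydroxy-6-(2-oxopentyl)-2H-pyran-2-one; 4 1-(2,4,6-trihydroxyphenyl)butan-1-one (butanoylphloroglucinol)
Product: 6 3,3'-[(5-butanoyl-2,4,6-trihydroxy-1,3-phenylene)bis(methylene)]bis[4-hydroxy-6-(2-oxopentyl)-2H-pyran-2-one], via pyrone Mannich base 5 (not isolated)
Conditions: 3 (2.2 equiv), Me2NCH2NMe2 (2.2 equiv), 1,4-dioxane, 0 to 20 °C; then 4 (1.0 equiv), 60 °C, N2 sparge; cold 1 M HCl
Reagents that add atoms: bis(dimethylamino)methane (first equivalent), CN(C)CN(C)C; bis(dimethylamino)methane (second equivalent), CN(C)CN(C)C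
Why: Mannich reaction at C3, the one strongly nucleophilic carbon of 3, then loss of dimethylamine to the 3-methylene pyrandione, which each of the two free ring carbons of 4 captures in a Friedel–Crafts-type Michael addition (carba-Betti-type methylene bridging); the electrophile is monofunctional and 4 has exactly two such carbons, so two molecules of 3 are taken up and the coupling ends at the 2:1 adduct, and no stereocentre is formed.

Step 3
Reactants: 6 3,3'-[(5-butanoyl-2,4,6-trihydroxy-1,3-phenylene)bis(methylene)]bis[4-hydroxy-6-(2-oxopentyl)-2H-pyran-2-one]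
Product: 8 1-{3,5-bis[(3-butanoyl-2,4,6-trihydroxyphenyl)methyl]-2,4,6-trihydroxyphenyl}butan-1-one, via ring-opened diester 7 (not isolated)
Conditions: Mg(OMe)2 (12 equiv), dry MeOH (0.01 M), 65 °C, Ar; then 1 M HCl, 0 °C
Reagents that add atoms: none
Why: Proposed new method: methoxide from the magnesium chelate opens each lactone to a 2-substituted methyl 3,5,7-trioxodecanoate, whose C6 carbanion attacks the C1 ester (Claisen/Dieckmann) and the resulting triketone enolises to the arene, so rings B and D form in the same flask with the CH2 bridge between two hydroxyls and a free CH opposite; the competing C2-to-C7 aldol is a dead end because C2 bears the benzylic substituent and cannot aromatise; the closest known reaction is the Mg(OMe)2-induced conversion of a single 4-hydroxy-6-(2-oxoalkyl)-2-pyrone into an acylphloroglucinol, here run twice on a 3-substituted pyrone; the two CH centres of 7 become sp2, so no stereocentre remains.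

Step 4
Reactants: 4 1-(2,4,6-trihydroxyphenyl)butan-1-one (butanoylphloroglucinol)
Product: 9 2-butanoyl-3,5-dihydroxy-4,4-dimethylcyclohexa-2,5-dien-1-one (butanoylfilicinic acid)
Conditions: NaOMe (4 equiv), MeI (2.5 equiv), MeOH, 0 to 20 °C; 1 M HCl
Reagents that add atoms: iodomethane (first methyl group), CI; iodomethane (second methyl group), CI
Why: Base-mediated C-methylation of the phloroglucinol anion in which the second methyl group enters at the same carbon and dearomatises the ring to the vinylogous acid (known gem-dimethylation of acylphloroglucinols to acylfilicinic acids); the product is achiral.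

Step 5
Reactants: 9 2-butanoyl-3,5-dihydroxy-4,4-dimethylcyclohexa-2,5-dien-1-one; 9 2-butanoyl-3,5-dihydroxy-4,4-dimethylcyclohexa-2,5-dien-1-one; 8 1-{3,5-bis[(3-butanoyl-2,4,6-trihydroxyphenyl)methyl]-2,4,6-trihydroxyphenyl}butan-1-one
Product: 11 1-{3,5-bis({3-butanoyl-5-[(5-butanoyl-2,4-dihydroxy-3,3-dimethyl-6-oxocyclohexa-1,4-dien-1-yl)methyl]-2,4,6-trihydroxyphenyl}methyl)-2,4,6-trihydroxyphenyl}butan-1-one (the achiral target), via filicinic Mannich base 10 (not isolated)
Conditions: 9 (2.4 equiv), Me2NCH2NMe2 (2.4 equiv), 1,4-dioxane, 0 to 20 °C; then 8 (1.0 equiv), 50 °C, N2 sparge; cold 1 M HCl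
Reagents that add atoms: bis(dimethylamino)methane (first equivalent), CN(C)CN(C)C; bis(dimethylamino)methane (second equivalent), CN(C)CN(C)C
Why: Mannich reaction at the single free ring carbon of 9, then elimination of dimethylamine to the 6-methylene triketone, which is captured in a Friedel–Crafts-type Michael addition by the one nucleophilic carbon left on each outer ring of 8; two molecules of 9 are taken up, the electrophile is monofunctional so the core cannot oligomerise, and no stereocentre is formed.

**Compound list**
1 | 4-hydroxy-6-methyl-2H-pyran-2-one (triacetic acid lactone) | CC1=CC(O)=CC(=O)O1 | starting material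
2 | methyl butanoate | CCCC(=O)OC | starting material
3 | 4-hydroxy-6-(2-oxopentyl)-2H-pyran-2-one | CCCC(=O)CC1=CC(O)=CC(=O)O1 | intermediate
4 | 1-(2,4,6-trihydroxyphenyl)butan-1-one (butanoylphloroglucinol) | CCCC(=O)c1c(O)cc(O)cc1O | starting material
5 | 3-[(dimethylamino)methyl]-4-hydroxy-6-(2-oxopentyl)-2H-pyran-2-one (not isolated) | CCCC(=O)CC1=CC(O)=C(CN(C)C)C(=O)O1 | intermediate
6 | 3,3'-[(5-butanoyl-2,4,6-trihydroxy-1,3-phenylene)bis(methylene)]bis[4-hydroxy-6-(2-oxopentyl)-2H-pyran-2-one] | CCCC(=O)c1c(O)c(CC2=C(O)C=C(CC(=O)CCC)OC2=O)c(O)c(CC2=C(O)C=C(CC(=O)CCC)OC2=O)c1O | intermediate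
7 | dimethyl 2,2'-[(5-butanoyl-2,4,6-trihydroxy-1,3-phenylene)bis(methylene)]bis(3,5,7-trioxodecanoate) (not isolated; both C2 centres undefined, mixture, erased in the same flask) | CCCC(=O)CC(=O)CC(=O)C(Cc1c(O)c(CC(C(=O)OC)C(=O)CC(=O)CC(=O)CCC)c(O)c(C(=O)CCC)c1O)C(=O)OC | intermediate
8 | 1-{3,5-bis[(3-butanoyl-2,4,6-trihydroxyphenyl)methyl]-2,4,6-trihydroxyphenyl}butan-1-one | CCCC(=O)c1c(O)cc(O)c(Cc2c(O)c(Cc3c(O)cc(O)c(C(=O)CCC)c3O)c(O)c(C(=O)CCC)c2O)c1O | intermediate
9 | 2-butanoyl-3,5-dihydroxy-4,4-dimethylcyclohexa-2,5-dien-1-one (butanoylfilicinic acid) | CCCC(=O)C1=C(O)C(C)(C)C(O)=CC1=O | intermediate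
10 | 2-butanoyl-6-[(dimethylamino)methyl]-3,5-dihydroxy-4,4-dimethylcyclohexa-2,5-dien-1-one (not isolated) | CCCC(=O)C1=C(O)C(C)(C)C(O)=C(CN(C)C)C1=O | intermediate
11 | 1-{3,5-bis({3-butanoyl-5-[(5-butanoyl-2,4-dihydroxy-3,3-dimethyl-6-oxocyclohexa-1,4-dien-1-yl)methyl]-2,4,6-trihydroxyphenyl}methyl)-2,4,6-trihydroxyphenyl}butan-1-one (achiral) | CCCC(=O)C1=C(O)C(C)(C)C(O)=C(Cc2c(O)c(Cc3c(O)c(Cc4c(O)c(CC5=C(O)C(C)(C)C(O)=C(C(=O)CCC)C5=O)c(O)c(C(=O)CCC)c4O)c(O)c(C(=O)CCC)c3O)c(O)c(C(=O)CCC)c2O)C1=O | target

**Totals**
Total step count: 5.
Longest linear sequence: 4 steps (1, 2, 3, 5); step 4 is a one-step branch.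

**Steps most likely to fail, with fallbacks**

Step 3. The 3-substituted lactones may open slowly. Under hot alkoxide the central phenoxides can also expel an arm by retro-Michael cleavage, and the freshly formed outer rings could then capture the resulting quinone methide. The fallback gives up the pyrones and builds the core from ready-made arenes; it sets out from compound 4 and comes back at compound 8. Compound 4 is added slowly to bis(dimethylamino)methane (2.1 equiv, 1,4-dioxane, 0 to 20 °C) to give 1-{3,5-bis[(dimethylamino)methyl]-2,4,6-trihydroxyphenyl}butan-1-one F1, which has no free ring carbon. F1 is then heated at 90 °C with a large excess (8–10 equiv) of 4, so that each benzylic position is taken by a ring carbon of butanoylphloroglucinol, giving 8. The excess of 4 suppresses further bridging and is recovered.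

Step 5. Free 9 can trap its own methylene triketone to give the symmetrical dimer of 9. The liberated amine can also scramble methylene bridges at elevated temperature, and the second capping may lag. The fallback reverses the polarity; it sets out from compound 8 and comes back at compound 11. Compound 8 is aminomethylated at both free ring carbons with bis(dimethylamino)methane at 0 to 20 °C to give 1-{3,5-bis({3-butanoyl-5-[(dimethylamino)methyl]-2,4,6-trihydroxyphenyl}methyl)-2,4,6-trihydroxyphenyl}butan-1-one F2. F2 has no nucleophilic ring carbon left and is warmed with an excess of 9, which can only act as the nucleophile, to give 11.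

Step 2. Free 3 can capture its own methylene pyrandione to give the methylene-bis-pyrone. C5 or the side-chain methylene of 3 may compete with C3, and the adduct may cyclodehydrate (phenol oxygen onto pyrone C4). The fallback replaces the methylene transfer by a reductive alkylation; it sets out from compound 4 and comes back at compound 6. Vilsmeier–Haack diformylation of 4 (POCl3, DMF, then aqueous hydrolysis) gives 5-butanoyl-2,4,6-trihydroxybenzene-1,3-dicarbaldehyde F3. F3 is then joined to two equivalents of 3 in a proline-catalysed three-component reductive Knoevenagel alkylation with Hantzsch ester (EtOH, 40 °C), giving 6 directly.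

**Further compounds**
F1 | step 3 | 1-{3,5-bis[(dimethylamino)methyl]-2,4,6-trihydroxyphenyl}butan-1-one | CCCC(=O)c1c(O)c(CN(C)C)c(O)c(CN(C)C)c1O
F2 | step 5 | 1-{3,5-bis({3-butanoyl-5-[(dimethylamino)methyl]-2,4,6-trihydroxyphenyl}methyl)-2,4,6-trihydroxyphenyl}butan-1-one | CCCC(=O)c1c(O)c(CN(C)C)c(O)c(Cc2c(O)c(Cc3c(O)c(CN(C)C)c(O)c(C(=O)CCC)c3O)c(O)c(C(=O)CCC)c2O)c1O
F3 | step 2 | 5-butanoyl-2,4,6-trihydroxybenzene-1,3-dicarbaldehyde | CCCC(=O)c1c(O)c(C=O)c(O)c(C=O)c1O
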